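## The problem

Compound **19** is a dihydrochalcone. Ring A is a 2,2-dimethylchroman (O1, C2 with two methyl groups, C3, C4, C4a, C5 to C8, C8a) with hydroxyl groups on C5 and C7 and, between them on C6, the carbonyl of a C(=O)CH2CH2 chain. The chain ends at C1' of ring B, which carries OH on C3', OMe on C4' and a 3-methylbut-2-enyl (prenyl) group on C5'.

There is no stereocenter, so the difficulty lies only in where the groups sit and in which order they arrive. Three placements must be secured:
- the acyl group on C6 and not on C8;
- the methyl group on O4' while O3' stays free;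
- the prenyl group on C5' of ring B and not on the far more nucleophilic ring A.

The chain is saturated but the prenyl alkene must survive, so the chain reduction has to come before that alkene exists. The prenyl alkene is sensitive to protic acid, which can add across it or close it onto a neighbouring free phenol, and to hydrogenation. Ring A is a phloroglucinol-type arene that is easily oxidised and attacked by electrophiles.

The feature that makes the key step possible is the environment of O4'. Its ortho carbon C5' is free, its other ortho carbon C3' carries oxygen, and its para carbon C1' carries the chain. An allyl group leaving O4' in a [3,3] shift can therefore come to rest only on C5', and the same event frees O4' as the one phenol that has to be methylated.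

## Retrosynthesis

**19 to 18 to 17.** The three aryl O-CH2OMe bonds of **18** are cut last in the forward sense, and before that the O4'-CH3 bond. In **17** the O4' hydroxyl is the only free phenol, so methylation needs no selectivity. Methylating a free catechol or the free tetraphenol would give mixtures. The forward reactions are a plain Williamson methylation and a mild acetal cleavage. The cleavage is safe for the prenyl group because O4' is by then an ether and cannot add to the alkene.

**17 to 15.** The C5'-CH2 bond of the prenyl group is cut and the dimethyl-bearing carbon is reconnected to O4', giving the 1,1-dimethylallyl ether **15**. The neighbouring cuts are weaker: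
- Friedel-Crafts prenylation would strike ring A first.
- Cross-coupling at C5' needs a halide and a prenyl-metal reagent that can transpose.
- A shift from O3' would land on C2'.

The precursor is no simpler in atom count, but its ring B is the plain 3,4-dioxygenated pattern of a cheap aldehyde. The forward reaction must be a clean aromatic Claisen rearrangement that outruns loss of isoprene from the tertiary ether.

**15 to 12 and 8.** The C6-C(=O) bond is cut, giving the aryllithium **13** derived from chroman **12** and the N-methoxy-N-methylamide **8**. This splits the molecule into halves of similar size. Cutting the chain between its two CH2 carbons (aldol condensation, then enone reduction) would put a hydrogenation next to the allyl ether or make the route linear. Friedel-Crafts acylation of free diol **11** would need acid and would not distinguish C6 from C8. The forward reaction asks that lithiation of **12** occur at C6, between the two methoxymethyl (MOM) ethers, and that the hindered aryllithium add to the amide faster than it deprotonates it.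

**8 to 7 to 5 and 6.** The O4'-CMe2 bond is cut. A tertiary allylic ether cannot be made by direct substitution with a prenyl halide, which would give the linear ether. The carbon is therefore brought in as the tertiary propargyl chloride **6** under copper catalysis, and the alkyne of **7** is half-reduced to the alkene of **8**. The precursor **5** is a simple phenol with a finished, saturated chain.

**5 to 4 to 3 to 2 to 1.** The chain is cut at the former alkene of enamide **4**, back to aldehyde **3**, using a Horner-Wadsworth-Emmons reagent that already carries the N-methoxy-N-methylamide. One hydrogenation of **4** saturates the chain and removes the benzyl group from O4'. The two phenols of **1** are told apart by acidity: the 4-OH, para to the formyl group, is benzylated first (**2**), and the 3-OH then takes the MOM group (**3**).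

**12 to 11 to 9 and 10.** The two MOM ethers are removed, then the O1-C2 and C4-C4a bonds of the pyran are cut, leading to phloroglucinol **9** and isoprene **10**. Because the three ring carbons of **9** are equivalent, the annulation has a single constitutional outcome. The forward reaction only has to stop after one ring has formed.

## Roads not taken

**Alternative 1:** The cut is the pyran ring of ring A (C4-C4a formed, O1-C2 re-formed). The precursor is the aryl 1,1-dimethylpropargyl ether A2, whose ring A is symmetric about the axis through the acyl carbon and the para oxygen. Heating in N,N-diethylaniline would give the 2,2-dimethylchromene A1 through propargyl Claisen shift, hydrogen shift and 6-pi oxa-electrocyclisation.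
- Merit: the two ortho carbons of the para oxygen are equivalent, so the position of the acyl group relative to the pyran oxygen is fixed by symmetry. This is better than the chosen plan, which relies on the two MOM ethers of **12** to direct lithiation to C6.
- Weak points: A1 still holds a C3=C4 alkene that must be hydrogenated in the presence of the prenyl alkene of ring B on the way to **18**. That is the selection between two alkenes that the chosen plan never has to make. The cascade also does nothing for ring B, whose prenyl group in A2 still has to be introduced by a step of its own. Making A2 needs a para-selective propargylation and a separate protecting-group sequence.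
- Comparison: against the symmetry argument, the chosen plan sets a saturated chroman obtained in one step from **9** and **10**, the cooperative ortho-direction of two MOM groups, and fewer steps.

**Alternative 2:** The cuts are C7-O and C6-C(=O), made together. CsF would trigger 1,2-elimination of silyl and triflate from A4. The caesium carboxylate of acid A5 would add through oxygen at C7, and the C6 carbanion so formed would take the acyl group from that oxygen, giving the ortho-hydroxyaryl ketone A3.
- Merits: the union is convergent and runs under nearly neutral fluoride conditions with no organolithium near the chain. The inductive effect of the C5 oxygen directs the nucleophile to C7. O7 and O5 emerge differentiated. In mildness this road is better than the lithiation of the chosen plan.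
- Weak points: A4 is a penta-substituted chroman whose silyl and triflate groups must be placed regioselectively, so the C6 versus C8 question returns in a longer form. The acyl transfer competes with simple protonation of the aryl anion, which leaves an aryl ester. A5 is the valuable partner and its prenyl group again has to come from a separate operation.
- Comparison: the chosen plan sets against the milder coupling a two-step ring A fragment and a key step that solves the ring B substitution itself.

**Alternative 3:** The cut is the bond between the benzylic chain carbon and C1'. Pd(OAc)2 with a bulky electron-rich phosphine and Cs2CO3 would couple cyclopropanol A7 with aryl bromide A8. Beta-carbon elimination from the palladium alkoxide of A7 opens the three-membered ring, and reductive elimination joins the former ring CH2 to C1'. The product A6 is the same compound as **18**.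
- Merits: the chain is never an alkene, so the prenyl group can be present on A8 from the start. In this respect the road is as good as the chosen plan. It also arrives directly at the penultimate compound.
- Weak points: beta-hydride elimination from the divalent palladium homoenolate would give the enone. A7 is a tertiary cyclopropanol flanked by two ortho MOM ethers. It would have to come from aryllithium **13** and a cyclopropanone equivalent, or from a Kulinkovich reaction at a carbonyl shielded on both sides. A8 needs its prenyl group placed ortho to oxygen by yet another step.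
- Comparison: convergence is equal. The chosen plan uses the same aryllithium **13** directly in an acylation and places the prenyl group inside the key step.

Key step: step 10

## Route

Step 1
Reactants: 1 3,4-dihydroxybenzaldehyde
Product: 2 4-(benzyloxy)-3-hydroxybenzaldehyde
Conditions: BnBr (1.0 equiv), NaHCO3, DMF, 40 °C
Reagents that add atoms: benzyl bromide, BrCc1ccccc1
Why: Williamson ether synthesis; the 4-OH is para to the formyl group and clearly the more acidic phenol, so the weak base forms and benzylates that phenoxide and leaves the 3-OH free.

Step 2
Reactants: 2 4-(benzyloxy)-3-hydroxybenzaldehyde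
Product: 3 4-(benzyloxy)-3-(methoxymethoxy)benzaldehyde
Conditions: MOMCl, i-Pr2NEt, CH2Cl2, 0 °C to rt
Reagents that add atoms: chloromethyl methyl ether, COCCl
Why: O-alkylation of the remaining phenol by an alpha-chloro ether gives the MOM acetal, which is stable to base, hydride, hydrogenation and organolithium reagents and is removed only at the end.

Step 3
Reactants: 3 4-(benzyloxy)-3-(methoxymethoxy)benzaldehyde
Product: 4 (E)-3-[4-(benzyloxy)-3-(methoxymethoxy)phenyl]-N-methoxy-N-methylprop-2-enamide
Conditions: (EtO)2P(O)CH2C(O)N(OMe)Me, NaH, THF, 0 °C to rt
Reagents that add atoms: diethyl [2-[methoxy(methyl)amino]-2-oxoethyl]phosphonate, CCOP(=O)(CC(=O)N(C)OC)OCC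
Why: Horner-Wadsworth-Emmons olefination with a stabilised phosphonate anion should give the E enamide and installs the two chain carbons and the acylating group in one operation; the alkene geometry is of no consequence because it is reduced next.

Step 4
Reactants: 4 (E)-3-[4-(benzyloxy)-3-(methoxymethoxy)phenyl]-N-methoxy-N-methylprop-2-enamide
Product: 5 3-[4-hydroxy-3-(methoxymethoxy)phenyl]-N-methoxy-N-methylpropanamide
Conditions: H2 (1 atm), 10% Pd/C, EtOAc/EtOH, rt
Reagents that add atoms: none
Why: Catalytic hydrogenation saturates the conjugated alkene and hydrogenolyses the benzyl ether in the same flask; the MOM acetal and the N-O bond of the amide are expected to survive neutral, low-pressure conditions, and no other alkene is yet present.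

Step 5
Reactants: 5 3-[4-hydroxy-3-(methoxymethoxy)phenyl]-N-methoxy-N-methylpropanamide; 6 3-chloro-3-methylbut-1-yne
Product: 7 N-methoxy-3-[3-(methoxymethoxy)-4-[(2-methylbut-3-yn-2-yl)oxy]phenyl]-N-methylpropanamide
Conditions: CuCl2·2H2O (cat.), DBU, MeCN, 0 °C
Reagents that add atoms: none
Why: Copper-catalysed propargylic etherification of a phenol with a tertiary propargyl chloride is the standard way to aryl 1,1-dimethylpropargyl ethers; it forms at 0 °C the tertiary C-O bond that direct substitution with an allylic halide cannot give.

Step 6
Reactants: 7 N-methoxy-3-[3-(methoxymethoxy)-4-[(2-methylbut-3-yn-2-yl)oxy]phenyl]-N-methylpropanamide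
Product: 8 N-methoxy-3-[3-(methoxymethoxy)-4-[(2-methylbut-3-en-2-yl)oxy]phenyl]-N-methylpropanamide
Conditions: H2 (1 atm), Pd/CaCO3 poisoned with Pb(OAc)2 (Lindlar catalyst), quinoline, EtOAc, rt
Reagents that add atoms: none
Why: Lindlar semihydrogenation of the terminal alkyne stops at the terminal alkene when hydrogen uptake is monitored; the product is kept at or below room temperature because it is already a Claisen substrate.

Step 7
Reactants: 9 phloroglucinol; 10 isoprene
Product: 11 2,2-dimethylchroman-5,7-diol
Conditions: Amberlyst 15 (polystyrenesulfonic acid resin, H+ form), THF/heptane, 65 °C, 9 in threefold excess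
Reagents that add atoms: none
Why: Acid-catalysed chromanylation of a phenol with a 1,3-diene: Friedel-Crafts prenylation of the arene followed by Markovnikov addition of the adjacent hydroxyl to the alkene; all ring carbons of 9 are equivalent, so only one constitution can form, and the excess of 9 holds back a second annulation.

Step 8
Reactants: 11 2,2-dimethylchroman-5,7-diol
Product: 12 5,7-bis(methoxymethoxy)-2,2-dimethylchroman
Conditions: MOMCl, i-Pr2NEt, CH2Cl2, 0 °C to rt
Reagents that add atoms: chloromethyl methyl ether, COCCl
Why: Double O-alkylation with the alpha-chloro ether protects both phenols and at the same time installs the two groups that will direct metalation to C6.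

Step 9
Reactants: 12 5,7-bis(methoxymethoxy)-2,2-dimethylchroman; 8 N-methoxy-3-[3-(methoxymethoxy)-4-[(2-methylbut-3-en-2-yl)oxy]phenyl]-N-methylpropanamide
Product: 15 1-[5,7-bis(methoxymethoxy)-2,2-dimethylchroman-6-yl]-3-[3-(methoxymethoxy)-4-[(2-methylbut-3-en-2-yl)oxy]phenyl]propan-1-one, via aryllithium 13 (not isolated), via lithium hemiaminal 14 (not isolated)
Conditions: n-BuLi (slightly less than 12), THF, 0 °C; then 8, −78 to 0 °C; aq. NH4Cl
Reagents that add atoms: none
Why: Directed ortho-metalation followed by Weinreb ketone synthesis; C6-H lies between two chelating MOM ethers whereas C8-H has only one beside the hindered ring oxygen, so lithiation should give 13, and the chelated adduct 14 holds the carbonyl masked until work-up so that the reaction stops at the ketone.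

Step 10
Reactants: 15 1-[5,7-bis(methoxymethoxy)-2,2-dimethylchroman-6-yl]-3-[3-(methoxymethoxy)-4-[(2-methylbut-3-en-2-yl)oxy]phenyl]propan-1-one
Product: 17 1-[5,7-bis(methoxymethoxy)-2,2-dimethylchroman-6-yl]-3-[4-hydroxy-3-(methoxymethoxy)-5-(3-methylbut-2-enyl)phenyl]propan-1-one, via dienone 16 (not isolated)
Conditions: N,N-diethylaniline (degassed), 120 °C, Ar
Reagents that add atoms: none
Why: This is the aromatic Claisen rearrangement of an aryl 1,1-dimethylallyl ether, the standard entry to ortho-prenylphenols. The ether reacts through a six-membered chair-like [3,3] transition state in which the terminal CH2 of the allyl unit bonds to C5' while the O4'-CMe2 bond breaks, so the unit arrives inverted as a 3-methylbut-2-enyl group with its alkene in the trisubstituted position. The first product is cyclohexadienone 16, which tautomerises by loss of the C5' hydrogen to restore the arene and free the O4' phenol of 17; no ring closes, and the only new sp3 centre (C5' of 16) is transient, so no stereocenter has to be controlled. Site selectivity is needed and is secured by ring B itself: a shift to C3' gives a dienone with a quaternary oxygen-bearing carbon that cannot enolise and returns to 15, and the para carbon C1' carries the chain, so only the C5' pathway has an exit. Chemoselectivity over heterolysis of the tertiary allylic C-O bond (loss of isoprene) and over acid-promoted closure of the new ortho-prenylphenol to a chroman is secured by the moderate temperature and the basic, acid-scavenging solvent. The three MOM acetals, the ketone and ring A take no part at this temperature. If the thermal reaction is slow, Eu(fod)3 (fod = 6,6,7,7,8,8,8-heptafluoro-2,2-dimethyloctane-3,5-dionate) in CHCl3 at 60 °C is the known Lewis-acid variant of the same shift.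

Step 11
Reactants: 17 1-[5,7-bis(methoxymethoxy)-2,2-dimethylchroman-6-yl]-3-[4-hydroxy-3-(methoxymethoxy)-5-(3-methylbut-2-enyl)phenyl]propan-1-one
Product: 18 1-[5,7-bis(methoxymethoxy)-2,2-dimethylchroman-6-yl]-3-[4-methoxy-3-(methoxymethoxy)-5-(3-methylbut-2-enyl)phenyl]propan-1-one
Conditions: MeI, K2CO3, acetone, 50 °C
Reagents that add atoms: iodomethane, CI
Why: Williamson methylation of the only free phenol, the one released by the rearrangement; carbonate is too weak a base to enolise and C-methylate the hindered aryl ketone.

Step 12
Reactants: 18 1-[5,7-bis(methoxymethoxy)-2,2-dimethylchroman-6-yl]-3-[4-methoxy-3-(methoxymethoxy)-5-(3-methylbut-2-enyl)phenyl]propan-1-one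
Product: 19 1-(5,7-dihydroxy-2,2-dimethylchroman-6-yl)-3-[3-hydroxy-4-methoxy-5-(3-methylbut-2-enyl)phenyl]propan-1-one
Conditions: 3 M aq. HCl, MeOH, 40 °C
Reagents that add atoms: none
Why: Acid-catalysed acetal exchange with methanol removes the three MOM groups as dimethoxymethane; O4' is now a methyl ether, so the prenyl group has no neighbouring phenol to close onto, and a short, mild treatment should leave the trisubstituted alkene untouched.

## Compound list

1 | 3,4-dihydroxybenzaldehyde | O=Cc1ccc(O)c(O)c1 | starting material
2 | 4-(benzyloxy)-3-hydroxybenzaldehyde | O=Cc1ccc(OCc2ccccc2)c(O)c1 | intermediate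
3 | 4-(benzyloxy)-3-(methoxymethoxy)benzaldehyde | COCOc1cc(C=O)ccc1OCc1ccccc1 | intermediate
4 | (E)-3-[4-(benzyloxy)-3-(methoxymethoxy)phenyl]-N-methoxy-N-methylprop-2-enamide | COCOc1cc(/C=C/C(=O)N(C)OC)ccc1OCc1ccccc1 | intermediate
5 | 3-[4-hydroxy-3-(methoxymethoxy)phenyl]-N-methoxy-N-methylpropanamide | COCOc1cc(CCC(=O)N(C)OC)ccc1O | intermediate
6 | 3-chloro-3-methylbut-1-yne | C#CC(C)(C)Cl | starting material
7 | N-methoxy-3-[3-(methoxymethoxy)-4-[(2-methylbut-3-yn-2-yl)oxy]phenyl]-N-methylpropanamide | COCOc1cc(CCC(=O)N(C)OC)ccc1OC(C)(C)C#C | intermediate
8 | N-methoxy-3-[3-(methoxymethoxy)-4-[(2-methylbut-3-en-2-yl)oxy]phenyl]-N-methylpropanamide | COCOc1cc(CCC(=O)N(C)OC)ccc1OC(C)(C)C=C | intermediate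
9 | phloroglucinol (benzene-1,3,5-triol) | Oc1cc(O)cc(O)c1 | starting material
10 | isoprene (2-methylbuta-1,3-diene) | C=CC(C)=C | starting material
11 | 2,2-dimethylchroman-5,7-diol | CC1(C)CCc2c(O)cc(O)cc2O1 | intermediate
12 | 5,7-bis(methoxymethoxy)-2,2-dimethylchroman | COCOc1cc(OCOC)c2c(c1)OC(C)(C)CC2 | intermediate
13 | [5,7-bis(methoxymethoxy)-2,2-dimethylchroman-6-yl]lithium (formed in the flask) | COCOc1cc2c(c(OCOC)c1[Li])CCC(C)(C)O2 | intermediate
14 | lithium 1-[5,7-bis(methoxymethoxy)-2,2-dimethylchroman-6-yl]-1-[methoxy(methyl)amino]-3-[3-(methoxymethoxy)-4-[(2-methylbut-3-en-2-yl)oxy]phenyl]propan-1-olate (formed in the flask, racemic) | [Li]OC(CCc1ccc(OC(C)(C)C=C)c(OCOC)c1)(N(C)OC)c1c(OCOC)cc2c(c1OCOC)CCC(C)(C)O2 | intermediate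
15 | 1-[5,7-bis(methoxymethoxy)-2,2-dimethylchroman-6-yl]-3-[3-(methoxymethoxy)-4-[(2-methylbut-3-en-2-yl)oxy]phenyl]propan-1-one | C=CC(C)(C)Oc1ccc(CCC(=O)c2c(OCOC)cc3c(c2OCOC)CCC(C)(C)O3)cc1OCOC | intermediate
16 | 4-[3-[5,7-bis(methoxymethoxy)-2,2-dimethylchroman-6-yl]-3-oxopropyl]-2-(methoxymethoxy)-6-(3-methylbut-2-enyl)cyclohexa-2,4-dien-1-one (formed in the flask, racemic, transient) | CC(C)=CCC1C=C(CCC(=O)c2c(OCOC)cc3c(c2OCOC)CCC(C)(C)O3)C=C(OCOC)C1=O | intermediate
17 | 1-[5,7-bis(methoxymethoxy)-2,2-dimethylchroman-6-yl]-3-[4-hydroxy-3-(methoxymethoxy)-5-(3-methylbut-2-enyl)phenyl]propan-1-one | CC(C)=CCc1cc(CCC(=O)c2c(OCOC)cc3c(c2OCOC)CCC(C)(C)O3)cc(OCOC)c1O | intermediate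
18 | 1-[5,7-bis(methoxymethoxy)-2,2-dimethylchroman-6-yl]-3-[4-methoxy-3-(methoxymethoxy)-5-(3-methylbut-2-enyl)phenyl]propan-1-one | COc1c(OCOC)cc(CCC(=O)c2c(OCOC)cc3c(c2OCOC)CCC(C)(C)O3)cc1CC=C(C)C | intermediate
19 | 1-(5,7-dihydroxy-2,2-dimethylchroman-6-yl)-3-[3-hydroxy-4-methoxy-5-(3-methylbut-2-enyl)phenyl]propan-1-one (CNP0408176.0) | COc1c(O)cc(CCC(=O)c2c(O)cc3c(c2O)CCC(C)(C)O3)cc1CC=C(C)C | target

## Step count and risks

Total: 12 steps. Longest linear sequence: 10 steps from **1** (steps 1 to 6 and 9 to 12). The ring A branch (steps 7 and 8) joins at step 9.

**Step 10 (key step).** The tertiary allylic C-O bond may ionise instead of rearranging, which loses isoprene and returns the O4' phenol without its prenyl group. The freed ortho-prenylphenol may also add to its own alkene on prolonged heating. The ether may further rearrange too early, during steps 6 to 9, if it is warmed.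

The fallback gives up the oxygen-to-carbon delivery and builds the C5'-CH2 bond by cross-coupling. It sets out from **5** and comes back at **18**.
- Ortho-bromination of **5** with N-bromosuccinimide and catalytic i-Pr2NH in CH2Cl2 should give 3-[3-bromo-4-hydroxy-5-(methoxymethoxy)phenyl]-N-methoxy-N-methylpropanamide F1. The para position is blocked by the chain and the other ortho position by oxygen.
- Methylation with MeI and K2CO3 gives 3-[3-bromo-4-methoxy-5-(methoxymethoxy)phenyl]-N-methoxy-N-methylpropanamide F2.
- Stille coupling with tributyl(3-methylbut-2-enyl)stannane and Pd(PPh3)4 (zerovalent palladium) in DMF gives N-methoxy-3-[4-methoxy-3-(methoxymethoxy)-5-(3-methylbut-2-enyl)phenyl]-N-methylpropanamide F3.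
- Acylation of aryllithium **13** with F3 under the conditions of step 9 then gives **18**.

**Step 9.** The hindered aryllithium may act as a base toward the alpha-methylene group of the amide instead of adding to it. Part of the metalation may fall on C8, and residual n-BuLi may attack the amide.

The fallback replaces acyl substitution by addition to an aldehyde followed by oxidation. It sets out from **8** and comes back at **15**.
- Reduction of **8** with i-Bu2AlH in THF at −78 °C gives 3-[3-(methoxymethoxy)-4-[(2-methylbut-3-en-2-yl)oxy]phenyl]propanal F4.
- Addition of **13** at −78 °C gives racemic 1-[5,7-bis(methoxymethoxy)-2,2-dimethylchroman-6-yl]-3-[3-(methoxymethoxy)-4-[(2-methylbut-3-en-2-yl)oxy]phenyl]propan-1-ol F5. A C8-derived isomer could be removed at this stage.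
- Oxidation with Dess-Martin periodinane in CH2Cl2 gives **15**.

**Step 7.** The product **11** is about as nucleophilic as **9**, so a second annulation to bis-chromans, or prenylation without ring closure, may compete.

The fallback builds the pyran ring with a deactivating carbonyl group in place and removes that group afterwards. It sets out from **9** and comes back at **11**.
- Condensation of **9** with 3-methylbut-2-enoic acid in MeSO3H/P2O5 (Friedel-Crafts acylation and oxa-Michael closure) gives 5,7-dihydroxy-2,2-dimethylchroman-4-one F6. The ketone stops further substitution.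
- Clemmensen reduction (Zn(Hg), aq. HCl, EtOH) takes the C4 carbonyl to CH2 and gives **11**.

**Step 5 (with step 6).** Substitution at the electron-rich, ortho-substituted phenol may be slow and elimination of **6** to the enyne may take over. In step 6 the reduction may run on to the saturated ether.

The fallback sets out from **5** and comes back at **8**, passing no new compound. Decarboxylative O-allylation of **5** with tert-butyl 2-methylbut-3-en-2-yl carbonate and Pd(PPh3)4 (zerovalent palladium) in THF at 0 °C attacks the more substituted end of the pi-allyl complex and gives the tertiary ether **8** directly.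

**Step 12.** Protic acid may add methanol or HCl across the prenyl alkene, and formaldehyde equivalents set free may be captured by the nucleophilic C8 of ring A.

The fallback replaces protic solvolysis by silyl transfer. It sets out from **18** and comes back at **19**.
- TMSOTf and 2,2'-bipyridyl in CH2Cl2 at 0 °C convert the three aryl MOM ethers into the tris(trimethylsilyl) ether 1-[2,2-dimethyl-5,7-bis(trimethylsilyloxy)chroman-6-yl]-3-[4-methoxy-5-(3-methylbut-2-enyl)-3-(trimethylsilyloxy)phenyl]propan-1-one F7. No free Brønsted acid is present.
- Addition of water hydrolyses the silyl ethers to **19**.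

## Further compounds

F1 | step 10 | 3-[3-bromo-4-hydroxy-5-(methoxymethoxy)phenyl]-N-methoxy-N-methylpropanamide | COCOc1cc(CCC(=O)N(C)OC)cc(Br)c1O
F2 | step 10 | 3-[3-bromo-4-methoxy-5-(methoxymethoxy)phenyl]-N-methoxy-N-methylpropanamide | COCOc1cc(CCC(=O)N(C)OC)cc(Br)c1OC
F3 | step 10 | N-methoxy-3-[4-methoxy-3-(methoxymethoxy)-5-(3-methylbut-2-enyl)phenyl]-N-methylpropanamide | COCOc1cc(CCC(=O)N(C)OC)cc(CC=C(C)C)c1OC
F4 | step 9 | 3-[3-(methoxymethoxy)-4-[(2-methylbut-3-en-2-yl)oxy]phenyl]propanal | COCOc1cc(CCC=O)ccc1OC(C)(C)C=C
F5 | step 9 | 1-[5,7-bis(methoxymethoxy)-2,2-dimethylchroman-6-yl]-3-[3-(methoxymethoxy)-4-[(2-methylbut-3-en-2-yl)oxy]phenyl]propan-1-ol (racemic) | C=CC(C)(C)Oc1ccc(CCC(O)c2c(OCOC)cc3c(c2OCOC)CCC(C)(C)O3)cc1OCOC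
F6 | step 7 | 5,7-dihydroxy-2,2-dimethylchroman-4-one | CC1(C)CC(=O)c2c(O)cc(O)cc2O1
F0 | step 5 | none | none
F7 | step 12 | 1-[2,2-dimethyl-5,7-bis(trimethylsilyloxy)chroman-6-yl]-3-[4-methoxy-5-(3-methylbut-2-enyl)-3-(trimethylsilyloxy)phenyl]propan-1-one | COc1c(O[Si](C)(C)C)cc(CCC(=O)c2c(O[Si](C)(C)C)cc3c(c2O[Si](C)(C)C)CCC(C)(C)O3)cc1CC=C(C)C
A1 | alternative 1 | 1-[5,7-bis(methoxymethoxy)-2,2-dimethyl-2H-chromen-6-yl]-3-[4-methoxy-3-(methoxymethoxy)-5-(3-methylbut-2-enyl)phenyl]propan-1-one | COc1c(OCOC)cc(CCC(=O)c2c(OCOC)cc3c(c2OCOC)C=CC(C)(C)O3)cc1CC=C(C)C
A2 | alternative 1 | 1-[2,6-bis(methoxymethoxy)-4-[(2-methylbut-3-yn-2-yl)oxy]phenyl]-3-[4-methoxy-3-(methoxymethoxy)-5-(3-methylbut-2-enyl)phenyl]propan-1-one | COc1c(OCOC)cc(CCC(=O)c2c(OCOC)cc(OC(C)(C)C#C)cc2OCOC)cc1CC=C(C)C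
A3 | alternative 2 | 1-[7-hydroxy-5-(methoxymethoxy)-2,2-dimethylchroman-6-yl]-3-[4-methoxy-3-(methoxymethoxy)-5-(3-methylbut-2-enyl)phenyl]propan-1-one | COc1c(OCOC)cc(CCC(=O)c2c(O)cc3c(c2OCOC)CCC(C)(C)O3)cc1CC=C(C)C
A4 | alternative 2 | 5-(methoxymethoxy)-2,2-dimethyl-6-(trimethylsilyl)chroman-7-yl trifluoromethanesulfonate | COCOc1c([Si](C)(C)C)c(OS(=O)(=O)C(F)(F)F)cc2c1CCC(C)(C)O2
A5 | alternative 2 | 3-[4-methoxy-3-(methoxymethoxy)-5-(3-methylbut-2-enyl)phenyl]propanoic acid | COc1c(OCOC)cc(CCC(=O)O)cc1CC=C(C)C
A6 | alternative 3 | 1-[5,7-bis(methoxymethoxy)-2,2-dimethylchroman-6-yl]-3-[4-methoxy-3-(methoxymethoxy)-5-(3-methylbut-2-enyl)phenyl]propan-1-one (identical with 18) | COc1c(OCOC)cc(CCC(=O)c2c(OCOC)cc3c(c2OCOC)CCC(C)(C)O3)cc1CC=C(C)C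
A7 | alternative 3 | 1-[5,7-bis(methoxymethoxy)-2,2-dimethylchroman-6-yl]cyclopropan-1-ol | COCOc1cc2c(c(OCOC)c1C1(O)CC1)CCC(C)(C)O2
A8 | alternative 3 | 5-bromo-2-methoxy-1-(methoxymethoxy)-3-(3-methylbut-2-enyl)benzene | COc1c(OCOC)cc(Br)cc1CC=C(C)C
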